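**Retrosynthetic overview**

1. The strategy rests on ring B, the 4-hydroxyphenyl ring (C1'–C6', hydroxyl on C4') on C2 of the chromen-4-one. It is cut at C1'–C2' and C5'–C6' into a C2-ethynyl group (C1', C6') and 1-methoxy-3-(trimethylsilyloxy)butadiene (C2'–C5'), joined by Diels–Alder reaction and loss of methanol.
2. The 2-ethynylchromone comes from the 2-carbaldehyde by one-carbon homologation, and the aldehyde from a chromone-2-carboxylate.
3. Ring C (O1, C2, C3, C4) is closed by crossed Claisen condensation of an omega-MOM-oxy 2-hydroxyacetophenone with diethyl oxalate, followed by base-mediated dehydration, so C3 carries its oxygen from the start.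
4. Ring A is bought as 2,4,6-trihydroxyacetophenone; C-prenylation and selective MOM protection decide that the phenol next to the prenyl group becomes O1 (prenyl on C8).
5. Ring order: A (bought), C (steps 5–6), B (step 10); the MOM ethers are removed last.

Key step: step 10

Remark: the target is achiral; chromen-4-one numbering (O1, C2–C4, C4a, C5–C8, C8a) is used, primed numbers belong to ring B, and MOM is methoxymethyl.

**Route**

Step 1
Reactants: 1 2,4,6-trihydroxyacetophenone; 2 1-bromo-3-methylbut-2-ene (prenyl bromide)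
Product: 3 1-[2,4,6-trihydroxy-3-(3-methylbut-2-enyl)phenyl]ethanone
Conditions: 2 (1.0 equiv), DBU (1.1 equiv), THF, 0 °C → rt
Reagents that add atoms: none
Why: C-alkylation of the ambident phloroacetophenone anion (C-prenylation of a phloroglucinol); the two open ring positions are equivalent, so only one mono-C-prenyl isomer can form, and limiting the bromide should hold down O- and di-alkylation.

Step 2
Reactants: 3 1-[2,4,6-trihydroxy-3-(3-methylbut-2-enyl)phenyl]ethanone
Product: 4 1-[2-hydroxy-4,6-bis(methoxymethoxy)-3-(3-methylbut-2-enyl)phenyl]ethanone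
Conditions: MOMCl (2.3 equiv), i-Pr2NEt (3 equiv), CH2Cl2, 0 °C → rt
Reagents that add atoms: chloromethyl methyl ether (MOMCl), COCCl
Why: MOM ether formation at the unchelated 4-OH and the less hindered 6-OH, while the 2-OH, hydrogen-bonded to the ketone and flanked by the prenyl group, should stay free, which fixes the later ring closure at the oxygen next to the prenyl group.

Step 3
Reactants: 4 1-[2-hydroxy-4,6-bis(methoxymethoxy)-3-(3-methylbut-2-enyl)phenyl]ethanone
Product: 5 2-hydroxy-1-[2-hydroxy-4,6-bis(methoxymethoxy)-3-(3-methylbut-2-enyl)phenyl]ethanone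
Conditions: KN(SiMe3)2 (2.3 equiv), THF, −78 °C; 3-phenyl-2-(phenylsulfonyl)oxaziridine (1.2 equiv), −78 °C; AcOH
Reagents that add atoms: 3-phenyl-2-(phenylsulfonyl)oxaziridine (Davis oxaziridine), O=S(=O)(N1OC1c1ccccc1)c1ccccc1
Why: Davis enolate hydroxylation of the phenoxide–enolate dianion at the enolate carbon by an oxidant that does not epoxidise the isolated prenyl olefin, the potassium counter-ion limiting addition to the sulfonimine by-product.

Step 4
Reactants: 5 2-hydroxy-1-[2-hydroxy-4,6-bis(methoxymethoxy)-3-(3-methylbut-2-enyl)phenyl]ethanone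
Product: 6 1-[2-hydroxy-4,6-bis(methoxymethoxy)-3-(3-methylbut-2-enyl)phenyl]-2-(methoxymethoxy)ethanone
Conditions: MOMCl (1.2 equiv), i-Pr2NEt (2 equiv), CH2Cl2, 0 °C
Reagents that add atoms: chloromethyl methyl ether (MOMCl), COCCl
Why: MOM protection of the primary alcohol, the chelated and hindered phenol that resisted MOMCl in step 2 being expected to stay free when little excess chloride is used.

Step 5
Reactants: 6 1-[2-hydroxy-4,6-bis(methoxymethoxy)-3-(3-methylbut-2-enyl)phenyl]-2-(methoxymethoxy)ethanone; 7 diethyl oxalate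
Product: 9 ethyl 2-hydroxy-3,5,7-tris(methoxymethoxy)-8-(3-methylbut-2-enyl)-4-oxochromane-2-carboxylate (racemic diastereomer mixture), via open-chain diketo ester 8 (not isolated)
Conditions: LiN(SiMe3)2 (3.3 equiv), THF, −78 °C; 7 (2 equiv), −78 → 0 °C; AcOH
Reagents that add atoms: none
Why: Crossed Claisen condensation of the ketone enolate with the non-enolisable oxalate, driven by deprotonation of the 1,3-dicarbonyl product 8; on the acetic acid quench the phenol adds to the ketone of the alpha-keto ester to give the six-membered hemiketal.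

Step 6
Reactants: 9 ethyl 2-hydroxy-3,5,7-tris(methoxymethoxy)-8-(3-methylbut-2-enyl)-4-oxochromane-2-carboxylate
Product: 11 ethyl 3,5,7-tris(methoxymethoxy)-8-(3-methylbut-2-enyl)-4-oxochromene-2-carboxylate, via hemiketal methanesulfonate 10 (not isolated)
Conditions: MsCl (1.5 equiv), Et3N (4 equiv), CH2Cl2, 0 °C → rt
Reagents that add atoms: none
Why: Dehydration of a beta-hydroxy ketone by sulfonylation of the tertiary hemiketal hydroxyl and E1cB elimination across C2–C3 (C3–H is alpha to the C4 ketone), a base-mediated substitute for the usual acid-catalysed chromone closure that spares the MOM ethers and the prenyl olefin.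

Step 7
Reactants: 11 ethyl 3,5,7-tris(methoxymethoxy)-8-(3-methylbut-2-enyl)-4-oxochromene-2-carboxylate
Product: 12 2-(hydroxymethyl)-3,5,7-tris(methoxymethoxy)-8-(3-methylbut-2-enyl)chromen-4-one
Conditions: NaBH4 (2 equiv), MeOH–THF, 0 °C
Reagents that add atoms: none
Why: Borohydride reduction of an activated ester, the carboxylate on the oxygen-bearing C2 being the most electrophilic carbonyl while the vinylogous-ester C4 carbonyl is inert to NaBH4 at 0 °C, as with simple chromone-2-carboxylates.

Step 8
Reactants: 12 2-(hydroxymethyl)-3,5,7-tris(methoxymethoxy)-8-(3-methylbut-2-enyl)chromen-4-one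
Product: 13 3,5,7-tris(methoxymethoxy)-8-(3-methylbut-2-enyl)-4-oxochromene-2-carbaldehyde
Conditions: Dess–Martin periodinane (1.3 equiv), pyridine, CH2Cl2, rt
Reagents that add atoms: none
Why: Dess–Martin oxidation of the primary allylic alcohol to the aldehyde under buffered, non-acidic conditions that leave the olefin and the acetals untouched.

Step 9
Reactants: 13 3,5,7-tris(methoxymethoxy)-8-(3-methylbut-2-enyl)-4-oxochromene-2-carbaldehyde
Product: 14 2-ethynyl-3,5,7-tris(methoxymethoxy)-8-(3-methylbut-2-enyl)chromen-4-one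
Conditions: dimethyl (1-diazo-2-oxopropyl)phosphonate (1.5 equiv), K2CO3 (2 equiv), MeOH–THF, 0 °C → rt
Reagents that add atoms: dimethyl (1-diazo-2-oxopropyl)phosphonate (Ohira–Bestmann reagent), COP(=O)(OC)C(=[N+]=[N-])C(C)=O
Why: Ohira–Bestmann (Seyferth–Gilbert) homologation, in which the diazomethylphosphonate anion released by methanolysis adds to the aldehyde, phosphate elimination gives the diazoalkene, and loss of N2 with a 1,2-hydride shift gives the terminal alkyne.

Step 10
Reactants: 14 2-ethynyl-3,5,7-tris(methoxymethoxy)-8-(3-methylbut-2-enyl)chromen-4-one; 15 (E)-1-methoxy-3-(trimethylsilyloxy)buta-1,3-diene (Danishefsky's diene)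
Product: 18 2-(4-hydroxyphenyl)-3,5,7-tris(methoxymethoxy)-8-(3-methylbut-2-enyl)chromen-4-one, via cyclohexadiene cycloadduct 16 (not isolated), via aryl trimethylsilyl ether 17 (not isolated)
Conditions: 15 (5 equiv), toluene, 130 °C, sealed tube; then 0.1 M HCl, THF–H2O, 0 °C
Reagents that add atoms: none
Why: Proposed new method: the ethynyl group of 14 is conjugated through C2=C3 to the C4 carbonyl and so acts as a vinylogous ynone with an electrophilic terminal carbon, which should undergo a thermal, asynchronous but concerted (4+2) cycloaddition with the electron-rich diene 15; the closest known reaction type is the Diels–Alder reaction of this diene with propiolates and ethynyl ketones followed by aromatisation to 4-substituted phenols, which has not been run on a 2-ethynylchromone. Ring B closes by intermolecular (4+2) cycloaddition, the bonds C1'–C2' and C5'–C6' forming in the same step to give the cyclohexa-1,4-diene 16. In dilute acid the doubly allylic methoxy group of 16 ionises and C5' loses a proton to give aryl silyl ether 17, which is hydrolysed to phenol 18, while the aryl MOM ethers should survive 0.1 M HCl at 0 °C. No stereocentre remains, because the methoxy-bearing carbon of 16 forms as a racemate and then becomes aromatic. The step needs regioselectivity (hydroxyl para to C1'), which follows from bonding of the nucleophilic CH2 terminus of the diene to the alkyne terminus, where attack leaves the developing charge delocalised into the pyranone carbonyl. It also needs chemoselectivity for the alkyne, secured because the tetrasubstituted C2=C3 bond and the unactivated prenyl olefin are not dienophiles for this diene.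

Step 11
Reactants: 18 2-(4-hydroxyphenyl)-3,5,7-tris(methoxymethoxy)-8-(3-methylbut-2-enyl)chromen-4-one
Product: 19 8-prenylkaempferol, 3,5,7-trihydroxy-2-(4-hydroxyphenyl)-8-(3-methylbut-2-enyl)chromen-4-one
Conditions: 3 M aq. HCl, MeOH, 40 °C
Reagents that add atoms: none
Why: Acid-catalysed acetal exchange (methanolysis) of the three MOM ethers to dimethoxymethane, with acid strength and temperature kept low so that the 7-OH does not add to the protonated prenyl olefin.

**Compound list**

1 | 2,4,6-trihydroxyacetophenone | CC(=O)c1c(O)cc(O)cc1O | starting material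
2 | 1-bromo-3-methylbut-2-ene (prenyl bromide) | CC(C)=CCBr | starting material
3 | 1-[2,4,6-trihydroxy-3-(3-methylbut-2-enyl)phenyl]ethanone | CC(=O)c1c(O)cc(O)c(CC=C(C)C)c1O | intermediate
4 | 1-[2-hydroxy-4,6-bis(methoxymethoxy)-3-(3-methylbut-2-enyl)phenyl]ethanone | CC(=O)c1c(OCOC)cc(OCOC)c(CC=C(C)C)c1O | intermediate
5 | 2-hydroxy-1-[2-hydroxy-4,6-bis(methoxymethoxy)-3-(3-methylbut-2-enyl)phenyl]ethanone | OCC(=O)c1c(OCOC)cc(OCOC)c(CC=C(C)C)c1O | intermediate
6 | 1-[2-hydroxy-4,6-bis(methoxymethoxy)-3-(3-methylbut-2-enyl)phenyl]-2-(methoxymethoxy)ethanone | COCOCC(=O)c1c(OCOC)cc(OCOC)c(CC=C(C)C)c1O | intermediate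
7 | diethyl oxalate | CCOC(=O)C(=O)OCC | starting material
8 | ethyl 4-[2-hydroxy-4,6-bis(methoxymethoxy)-3-(3-methylbut-2-enyl)phenyl]-3-(methoxymethoxy)-2,4-dioxobutanoate, racemic, open-chain form (not isolated) | CCOC(=O)C(=O)C(OCOC)C(=O)c1c(OCOC)cc(OCOC)c(CC=C(C)C)c1O | intermediate
9 | ethyl 2-hydroxy-3,5,7-tris(methoxymethoxy)-8-(3-methylbut-2-enyl)-4-oxochromane-2-carboxylate, racemic mixture of C2/C3 diastereomers | CCOC(=O)C1(O)Oc2c(CC=C(C)C)c(OCOC)cc(OCOC)c2C(=O)C1OCOC | intermediate
10 | ethyl 2-(methylsulfonyloxy)-3,5,7-tris(methoxymethoxy)-8-(3-methylbut-2-enyl)-4-oxochromane-2-carboxylate, racemic diastereomer mixture (not isolated) | CCOC(=O)C1(OS(C)(=O)=O)Oc2c(CC=C(C)C)c(OCOC)cc(OCOC)c2C(=O)C1OCOC | intermediate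
11 | ethyl 3,5,7-tris(methoxymethoxy)-8-(3-methylbut-2-enyl)-4-oxochromene-2-carboxylate | CCOC(=O)c1oc2c(CC=C(C)C)c(OCOC)cc(OCOC)c2c(=O)c1OCOC | intermediate
12 | 2-(hydroxymethyl)-3,5,7-tris(methoxymethoxy)-8-(3-methylbut-2-enyl)chromen-4-one | OCc1oc2c(CC=C(C)C)c(OCOC)cc(OCOC)c2c(=O)c1OCOC | intermediate
13 | 3,5,7-tris(methoxymethoxy)-8-(3-methylbut-2-enyl)-4-oxochromene-2-carbaldehyde | O=Cc1oc2c(CC=C(C)C)c(OCOC)cc(OCOC)c2c(=O)c1OCOC | intermediate
14 | 2-ethynyl-3,5,7-tris(methoxymethoxy)-8-(3-methylbut-2-enyl)chromen-4-one | C#Cc1oc2c(CC=C(C)C)c(OCOC)cc(OCOC)c2c(=O)c1OCOC | intermediate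
15 | (E)-1-methoxy-3-(trimethylsilyloxy)buta-1,3-diene (Danishefsky's diene) | CO/C=C/C(=C)O[Si](C)(C)C | starting material
16 | 2-[6-methoxy-4-(trimethylsilyloxy)cyclohexa-1,4-dien-1-yl]-3,5,7-tris(methoxymethoxy)-8-(3-methylbut-2-enyl)chromen-4-one, racemic (not isolated) | COC1C=C(O[Si](C)(C)C)CC=C1c1oc2c(CC=C(C)C)c(OCOC)cc(OCOC)c2c(=O)c1OCOC | intermediate
17 | 3,5,7-tris(methoxymethoxy)-8-(3-methylbut-2-enyl)-2-[4-(trimethylsilyloxy)phenyl]chromen-4-one (not isolated) | C[Si](C)(C)Oc1ccc(cc1)-c1oc2c(CC=C(C)C)c(OCOC)cc(OCOC)c2c(=O)c1OCOC | intermediate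
18 | 2-(4-hydroxyphenyl)-3,5,7-tris(methoxymethoxy)-8-(3-methylbut-2-enyl)chromen-4-one | CC(C)=CCc1c(OCOC)cc(OCOC)c2c(=O)c(OCOC)c(-c3ccc(O)cc3)oc12 | intermediate
19 | 8-prenylkaempferol | CC(C)=CCc1c(O)cc(O)c2c(=O)c(O)c(-c3ccc(O)cc3)oc12 | target

**Step count and risks**

Total step count: 11. Longest linear sequence: 11 steps, from 1 to 19; compounds 2, 7 and 15 are bought.

Steps most likely to fail:

1. Step 10 (the proposed new method). The three alkoxy groups on the pyranone may leave the alkyne too weakly activated, so that the diene oligomerises or loses its silyl group before cycloaddition. The fallback uses known flavonol chemistry and brings ring B in as an aroyl unit. It sets out from 6: the lithium dianion of 6 (LiN(SiMe3)2, THF, −78 °C) is C-acylated with 1-[4-(methoxymethoxy)benzoyl]imidazole to give 1-[2-hydroxy-4,6-bis(methoxymethoxy)-3-(3-methylbut-2-enyl)phenyl]-2-(methoxymethoxy)-3-[4-(methoxymethoxy)phenyl]propane-1,3-dione F1. This diketone is cyclodehydrated through its one free phenol under buffered acid (NaOAc, AcOH, 80 °C) to 3,5,7-tris(methoxymethoxy)-2-[4-(methoxymethoxy)phenyl]-8-(3-methylbut-2-enyl)chromen-4-one F2. The four MOM ethers are then removed under the conditions of step 11, and the route comes back at 19.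

2. Step 9. Methoxide may add in conjugate fashion to the new pyranone-activated alkyne, or open the pyranone at C2 in basic methanol. The fallback homologates without a protic nucleophile and sets out from 13: Wittig reaction with the ylide from (chloromethyl)triphenylphosphonium chloride and NaN(SiMe3)2 (THF, −78 °C) gives 2-(2-chloroethenyl)-3,5,7-tris(methoxymethoxy)-8-(3-methylbut-2-enyl)chromen-4-one F3 as an E/Z mixture. Dehydrochlorination with LiN(SiMe3)2 (2.2 equiv, THF, −78 °C) then brings the route back at 14.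

3. Step 6. The phenol of the ring-opened tautomer may be sulfonylated, or the oxalyl unit lost by retro-Claisen cleavage, instead of dehydration. The fallback closes ring C with a one-carbon unit and functionalises C2 afterwards; it sets out from 6 and bypasses steps 5–8. Heating 6 with N,N-dimethylformamide dimethyl acetal (toluene, 100 °C) gives (Z)-3-(dimethylamino)-1-[2-hydroxy-4,6-bis(methoxymethoxy)-3-(3-methylbut-2-enyl)phenyl]-2-(methoxymethoxy)prop-2-en-1-one F4. This closes on silica gel or gentle warming, with loss of dimethylamine, to 3,5,7-tris(methoxymethoxy)-8-(3-methylbut-2-enyl)chromen-4-one F5. Lithiation of F5 at C2, between O1 and the 3-OMOM group, with LiN(i-Pr)2 (THF, −78 °C) and a DMF quench brings the route back at 13.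

**Further compounds**

F1 | step 10 | 1-[2-hydroxy-4,6-bis(methoxymethoxy)-3-(3-methylbut-2-enyl)phenyl]-2-(methoxymethoxy)-3-[4-(methoxymethoxy)phenyl]propane-1,3-dione (racemic) | COCOc1ccc(cc1)C(=O)C(OCOC)C(=O)c1c(OCOC)cc(OCOC)c(CC=C(C)C)c1O
F2 | step 10 | 3,5,7-tris(methoxymethoxy)-2-[4-(methoxymethoxy)phenyl]-8-(3-methylbut-2-enyl)chromen-4-one | COCOc1ccc(cc1)-c1oc2c(CC=C(C)C)c(OCOC)cc(OCOC)c2c(=O)c1OCOC
F3 | step 9 | 2-(2-chloroethenyl)-3,5,7-tris(methoxymethoxy)-8-(3-methylbut-2-enyl)chromen-4-one (E/Z mixture) | ClC=Cc1oc2c(CC=C(C)C)c(OCOC)cc(OCOC)c2c(=O)c1OCOC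
F4 | step 6 | (Z)-3-(dimethylamino)-1-[2-hydroxy-4,6-bis(methoxymethoxy)-3-(3-methylbut-2-enyl)phenyl]-2-(methoxymethoxy)prop-2-en-1-one | CN(C)/C=C(\OCOC)C(=O)c1c(OCOC)cc(OCOC)c(CC=C(C)C)c1O
F5 | step 6 | 3,5,7-tris(methoxymethoxy)-8-(3-methylbut-2-enyl)chromen-4-one | O=c1c(OCOC)coc2c(CC=C(C)C)c(OCOC)cc(OCOC)c12
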